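(The rate constants stand for no real mixture; the flask was simulated.)

Choose first which clock to watch in these two flasks: the catalyst's, which feeds target in, or the isomerisation's, which wears target down.

- green: starting material 0.089 M; reagent 0.222 M; free catalyst 0.32 mM; added ligand 0.19 mM; time 3.0 d
- red: starting material 0.089 M; reagent 0.222 M; free catalyst 0.32 mM; added ligand 0.19 mM; time 6.0 d

    target ⇌ isomer of the product (K1 = 2.7, k1 = 5.33 × 10⁻⁶ /s)
    free catalyst + added ligand ⇌ idle complex, settled at all times (K2 = 2540 /M)
    catalyst intermediate C → free catalyst + target (k3 = 0.00311 /s)
    reagent + free catalyst ⇌ catalyst intermediate A (K4 = 39 /M, k4 = 0.0471 /M/s)
    starting material + catalyst intermediate A → catalyst intermediate B (k5 = 4.02 /M/s)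
    catalyst intermediate B ⇌ by-product + catalyst intermediate C (K6 = 0.045 M, k6 = 0.0101 /s)

* which of the two there is more of at the end, green (target / isomer of the product)
* which of the two there is more of at the end, red (target / isomer of the product)
* final target, as a percentage of the starting material charged, in green
* final target, as a percentage of the starting material charged, in red

Two of us disputed this before any run. The first held that the isomerisation tells the story: target and isomer of the product relax together at 0.631 /d, both directions counted, towards 27.0% target, so if the whole charge counts as target from the start, the target share is 38.0% in green and 28.7% in red, with the isomer ahead in both.

The second, whose reckoning I take as my own, wrote the balance of the starting material, the limiting reagent, whose charge is smaller than that of the reagent. Each molecule used costs one round of the catalyst, and a round without by-product lasts 562 s, counting the waits in catalyst intermediate C, in catalyst intermediate B and as free catalyst with its idle complex, with the added ligand and the reagent taken at their charges, and leaving out the wait as catalyst intermediate A, which is 2.80 s at the charge of starting material. By-product sends intermediate C back to intermediate B, which lengthens the round in proportion to [by-product], by 318 s on average over the charge. Each catalyst must make 278 rounds, which makes 2.83 d the consumption time, the time the catalyst needs to use up the charge of starting material. Because this is longer than the relaxation time of 1.58 d, target arrives as a feed, not as a charge at the start. Taking the feed as even, the target made keeps on average 46.6% of its excess over equilibrium when the feed ends, and green, ending soon after that, keeps 41.9%. So I reckon green to end at 57.6% target, with more of target, and red, aged further, to end at 31.6% target, with more of isomer of the product.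

The forecast sides with this view but stands 2.6 percentage points under my green figure, giving 55% and more of target in green, 31% and more of isomer of the product in red, on the ground that “the target formed late has not yet had time to isomerise”.

The simulation gives 55.5% target against 44.1% isomer in green, where target leads with 0.226% of the starting material left at 3.00 d, and 31.4% target in red, where isomer of the product leads. The first view misses green by 18 points; its ground is the late flask, for it misses red by 2.7 points, and green reaches 27.0% at 30.0 d. The neighbour of red with 1.3 × 10⁻⁴ M of free catalyst has a consumption time of 6.98 d, longer than its 6.0 d, and the balance solved at that time leaves 10.6% of the starting material; that flask ends with 13% left and 36.9% target.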